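**Retrosynthetic overview**
1. Feature: in ring A (C1 ketone, C2 amide carbon, C3, C4 carbinol, C5/C6 oxirane; chain C1'–C7' from C4) C2 bears nitrogen as its only substituent and lies between C1 and C3. It is therefore put in last, as the carbon of dibromocarbene, into a cyclopentanone that already holds C4, C5 and C6 with their three stereocentres; the bromine it keeps is the handle for C2–N.
2. Disconnections, backwards: Si–O at C4; C2'–C3' (Stille coupling with the C3'–C7' bromodienamide of 2-aminocyclopentane-1,3-dione); C1'=C2' from an ethynyl group; C2–N (copper-catalysed amidation with (R,E)-4-methyloct-2-enamide); C1–C2 and C2–C3 (carbene ring expansion).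
3. Rings: the (S)-4-silyloxycyclopentenone ring is bought, the oxirane is closed on it (step 5), then the five-membered ring is enlarged to six-membered ring A (step 6); the cyclopentanedione ring is bought.
4. Stereocentres: C4 by acetylide addition anti to the silyloxy group, C5/C6 by epoxidation anti to the C4 silyl ether, the side-chain centre by auxiliary-controlled methylation.

Key step: step 6

Remark: the SMILES is read as the isomer with the C4 hydroxyl trans to the oxirane oxygen (triene chain cis to it), an R methyl-bearing centre in the octenoyl chain and all-E alkenes; the route is built for this isomer.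

**Route**

Step 1
Reactants: 1 (S)-4-(tert-butyldimethylsilyloxy)cyclopent-2-en-1-one; 2 (trimethylsilyl)acetylene
Product: 5 (1R,4S)-4-(tert-butyldimethylsilyloxy)-1-[(trimethylsilyl)ethynyl]cyclopent-2-en-1-ol (OH cis to OTBS), via lithium (trimethylsilyl)acetylide 3 (not isolated), via dichlorocerium acetylide 4 (not isolated)
Conditions: n-BuLi, THF, −78 °C; anhydrous CeCl3, −78 °C; then 1, −78 °C; aq NH4Cl
Reagents that add atoms: none
Why: Organocerium 1,2-addition to the enone carbonyl: the weakly basic cerium acetylide should add without enolisation or loss of the β-silyloxy group and approach the ring face opposite the silyloxy substituent, so the new tertiary carbinol (later C4 of ring A) carries OH cis to OTBS.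

Step 2
Reactants: 5 (1R,4S)-4-(tert-butyldimethylsilyloxy)-1-[(trimethylsilyl)ethynyl]cyclopent-2-en-1-ol
Product: 6 (1R,4S)-1-[(trimethylsilyl)ethynyl]cyclopent-2-ene-1,4-diol (cis-diol)
Conditions: HF·pyridine, pyridine, THF, 0 °C to rt
Reagents that add atoms: none
Why: Fluoride cleavage of the secondary TBS ether under pyridine-buffered HF, conditions under which the alkynyl C–Si bond and the ionisable tertiary alcohol are expected to persist; no stereocentre is touched.

Step 3
Reactants: 6 (1R,4S)-1-[(trimethylsilyl)ethynyl]cyclopent-2-ene-1,4-diol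
Product: 7 (R)-4-hydroxy-4-[(trimethylsilyl)ethynyl]cyclopent-2-en-1-one
Conditions: activated MnO2 (excess), CH2Cl2, rt
Reagents that add atoms: none
Why: Chemoselective allylic oxidation: MnO2 oxidises only the secondary allylic alcohol, so the former silyloxy carbon becomes the ketone C1 and the tertiary carbinol remains as the only stereocentre.

Step 4
Reactants: 7 (R)-4-hydroxy-4-[(trimethylsilyl)ethynyl]cyclopent-2-en-1-one
Product: 8 (R)-4-(triethylsilyloxy)-4-[(trimethylsilyl)ethynyl]cyclopent-2-en-1-one
Conditions: Et3SiOTf, 2,6-lutidine, CH2Cl2, −78 to 0 °C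
Reagents that add atoms: triethylsilyl trifluoromethanesulfonate, CC[Si](CC)(CC)OS(=O)(=O)C(F)(F)F
Why: Silyl triflate/lutidine silylation caps the hindered tertiary alcohol faster than the ketone is enol-silylated; the TES ether blocks retro-aldol cleavage and supplies the steric bias for step 5.

Step 5
Reactants: 8 (R)-4-(triethylsilyloxy)-4-[(trimethylsilyl)ethynyl]cyclopent-2-en-1-one
Product: 9 (1S,4S,5R)-4-(triethylsilyloxy)-4-[(trimethylsilyl)ethynyl]-6-oxabicyclo[3.1.0]hexan-2-one (oxirane cis to the alkynyl group and trans to OTES)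
Conditions: tBuOOH (decane), DBU, CH2Cl2, 0 °C
Reagents that add atoms: tert-butyl hydroperoxide, CC(C)(C)OO
Why: Weitz–Scheffer nucleophilic epoxidation: the peroxide anion adds to the β-carbon (C5) on the face opposite the bulky, electronegative C4 silyloxy group and the enolate closes the oxirane on that face, which sets C5 and C6; β-elimination of the silyloxy group would give a cyclopentadienone and is not expected.

Step 6
Reactants: 9 (1S,4S,5R)-4-(triethylsilyloxy)-4-[(trimethylsilyl)ethynyl]-6-oxabicyclo[3.1.0]hexan-2-one; 10 bromoform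
Product: 13 (1S,5S,6R)-3-bromo-5-(triethylsilyloxy)-5-[(trimethylsilyl)ethynyl]-7-oxabicyclo[4.1.0]hept-3-en-2-one (ring A numbering: 2-bromo-5,6-epoxy enone), via TMS enol ether 11 (not isolated), via dibromocyclopropane 12 (not isolated)
Conditions: (i) LiN(SiMe3)2, Me3SiCl (in situ quench), THF, −78 °C; pentane, filtration; (ii) 10, KOtBu, pentane, −30 °C to rt
Reagents that add atoms: none
Why: Deprotonation can occur only at C3, because an enolate towards C6 would place a double bond in the oxirane, and in situ O-silylation traps the enolate as 11 before the C4 silyloxy group can be expelled. Dibromocarbene from CHBr3/KOtBu then adds in a concerted [2+1] fashion to the electron-rich C1=C3 enol ether in preference to the silylalkyne. In 12 the bromide lying over the five-membered ring ionises while the C1–C3 bond opens in a disrotatory two-electron electrocyclic process pushed by the siloxy oxygen, and loss of Me3SiBr from the oxocarbenium ion leaves the 2-bromo enone. The C1–C2 and C2–C3 bonds are thus new and six-membered ring A arises by cyclopropanation followed by electrocyclic ring enlargement, not by chain cyclisation; this is the established dihalocarbene ring expansion of cyclic silyl enol ethers to 2-halocycloalk-2-enones. No stereocentre is created: the two ring-fusion centres of 12 vanish on opening, so either face of carbene attack serves, and C4, C5 and C6 are untouched. The step needs regioselective enolisation, secured by the oxirane, and chemoselective carbene capture, secured by the nucleophilicity of the enol ether.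

Step 7
Reactants: 14 (R)-4-benzyl-2-oxazolidinone; 15 hexanoyl chloride
Product: 16 (R)-4-benzyl-3-hexanoyloxazolidin-2-one
Conditions: Et3N, DMAP (cat.), CH2Cl2, 0 °C to rt
Reagents that add atoms: none
Why: DMAP-catalysed N-acylation of the oxazolidinone by the acid chloride under amine base.

Step 8
Reactants: 16 (R)-4-benzyl-3-hexanoyloxazolidin-2-one
Product: 18 (R)-4-benzyl-3-[(R)-2-methylhexanoyl]oxazolidin-2-one, via sodium Z-enolate 17 (not isolated)
Conditions: NaN(SiMe3)2, THF, −78 °C; MeI, −78 °C
Reagents that add atoms: iodomethane, CI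
Why: Evans asymmetric alkylation: the sodium-chelated Z-enolate is methylated on the face away from the benzyl group, which with the (R)-auxiliary should give the (R)-2-methylhexanoyl centre; the minor diastereomer is separable by chromatography.

Step 9
Reactants: 18 (R)-4-benzyl-3-[(R)-2-methylhexanoyl]oxazolidin-2-one
Product: 19 (R)-2-methylhexan-1-ol
Conditions: LiBH4, MeOH (1 equiv), Et2O, 0 °C
Reagents that add atoms: none
Why: Reductive auxiliary removal: LiBH4 reduces the exocyclic imide carbonyl selectively without touching the α-centre and releases the recoverable oxazolidinone.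

Step 10
Reactants: 19 (R)-2-methylhexan-1-ol
Product: 21 (R,E)-4-methyloct-2-enamide, via (R)-2-methylhexanal 20 (not isolated)
Conditions: Pr4N[RuO4] (cat.), N-methylmorpholine N-oxide, 4 Å MS, CH2Cl2, rt; then Ph3P=CHCONH2, rt to 40 °C
Reagents that add atoms: (carbamoylmethylene)triphenylphosphorane, NC(=O)C=P(c1ccccc1)(c1ccccc1)c1ccccc1
Why: Ley–Griffith oxidation gives the volatile, epimerisable aldehyde under neutral conditions and the stabilised amide ylide is added to the same flask (sequential oxidation–Wittig olefination), a stabilised ylide giving the E-alkene.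

Step 11
Reactants: 13 the 2-bromo-5,6-epoxy enone; 21 (R,E)-4-methyloct-2-enamide
Product: 22 (R,E)-4-methyl-N-[(1S,5S,6R)-2-oxo-5-(triethylsilyloxy)-5-[(trimethylsilyl)ethynyl]-7-oxabicyclo[4.1.0]hept-3-en-3-yl]oct-2-enamide
Conditions: CuI (10 mol%), MeNHCH2CH2NHMe (20 mol%), K2CO3, toluene, 60 °C
Reagents that add atoms: none
Why: Goldberg-type copper-catalysed N-vinylation of a primary amide by a vinyl bromide: the diamine-ligated copper amidate inserts into the C2–Br bond and reductive elimination forms C2–N, while the insoluble carbonate in toluene should leave oxirane, TES ether and C-silyl group intact.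

Step 12
Reactants: 22 the C-silylated ethynyl amide
Product: 23 (R,E)-N-[(1S,5S,6R)-5-ethynyl-2-oxo-5-(triethylsilyloxy)-7-oxabicyclo[4.1.0]hept-3-en-3-yl]-4-methyloct-2-enamide
Conditions: K2CO3 (0.2 equiv), MeOH/THF, 0 °C
Reagents that add atoms: none
Why: Carbonate-catalysed methanolysis of the alkynyl C–Si bond (protodesilylation) is far faster than cleavage of the hindered tertiary TES ether, and substoichiometric base at low temperature limits exposure of the epoxy enone.

Step 13
Reactants: 23 the terminal alkyne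
Product: 24 (R,E)-4-methyl-N-[(1S,5S,6R)-2-oxo-5-[(E)-2-(tributylstannyl)ethenyl]-5-(triethylsilyloxy)-7-oxabicyclo[4.1.0]hept-3-en-3-yl]oct-2-enamide
Conditions: Bu3SnH, Pd(PPh3)2Cl2 (3 mol%), THF, 0 °C
Reagents that add atoms: tributyltin hydride, CCCC[SnH](CCCC)CCCC
Why: Palladium-catalysed hydrostannation: syn addition of Sn–H places tin on the terminal carbon because the internal carbon adjoins the quaternary silyloxy centre, giving the E-vinylstannane (C1'=C2'), and should outpace conjugate reduction of the amido enone.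

Step 14
Reactants: 25 pyridine–sulfur trioxide complex (pyridinium-1-sulfonate)
Product: 26 glutaconaldehyde potassium salt, potassium (1E,3E)-5-oxopenta-1,3-dien-1-olate
Conditions: KOH, H2O, −20 to 40 °C
Reagents that add atoms: potassium hydroxide, [K+].[OH-]
Why: Hydroxide adds to C2 of the N-sulfonated pyridinium, the ring opens (Zincke-type ring opening) and the N-sulfo imine is hydrolysed, giving the all-trans glutaconaldehyde enolate.

Step 15
Reactants: 26 glutaconaldehyde potassium salt
Product: 27 (2E,4E)-5-bromopenta-2,4-dienal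
Conditions: Ph3PBr2, CH2Cl2, 0 °C to rt
Reagents that add atoms: dibromotriphenylphosphorane, BrP(Br)(c1ccccc1)(c1ccccc1)c1ccccc1
Why: The enolate oxygen is activated as an oxyphosphonium ion and replaced by bromide through vinylogous addition–elimination with loss of Ph3PO; the conjugated bromodienal equilibrates to the E,E isomer.

Step 16
Reactants: 27 (2E,4E)-5-bromopenta-2,4-dienal
Product: 28 (2E,4E)-5-bromopenta-2,4-dienoic acid
Conditions: NaClO2, NaH2PO4, 2-methylbut-2-ene, tBuOH/H2O, 0 °C to rt
Reagents that add atoms: sodium chlorite, [Na+].[O-]Cl=O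
Why: Pinnick oxidation converts the enal into the acid without touching the vinyl bromide or the diene geometry, the alkene scavenger removing hypochlorous acid.

Step 17
Reactants: 29 cyclopentane-1,3-dione
Product: 30 2-nitrocyclopentane-1,3-dione (enol form)
Conditions: fuming HNO3, Et2O, 0 °C to rt
Reagents that add atoms: nitric acid, O[N+](=O)[O-]
Why: Electrophilic nitration at C2 of the enolised 1,3-dione, its only nucleophilic carbon.

Step 18
Reactants: 30 2-nitrocyclopentane-1,3-dione
Product: 31 2-amino-3-hydroxycyclopent-2-en-1-one hydrochloride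
Conditions: H2 (1 atm), 10% Pd/C, HCl, MeOH, rt
Reagents that add atoms: hydrogen chloride, Cl
Why: Catalytic hydrogenation of the nitro group; the amine is kept as its hydrochloride because the free 2-amino-1,3-dione self-condenses.

Step 19
Reactants: 28 (2E,4E)-5-bromopenta-2,4-dienoic acid; 31 2-amino-3-hydroxycyclopent-2-en-1-one hydrochloride
Product: 33 (2E,4E)-5-bromo-N-(2-hydroxy-5-oxocyclopent-1-en-1-yl)penta-2,4-dienamide, via acid chloride 32 (not isolated)
Conditions: (i) (COCl)2, DMF (cat.), CH2Cl2, 0 °C to rt, evaporation; (ii) 31, Et3N, DMF/CH2Cl2, 0 °C to rt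
Reagents that add atoms: none
Why: Acid chloride formation under Vilsmeier catalysis and N-acylation of the amine freed in situ; any O-acylated enol ester should pass to the more stable amide by O-to-N acyl transfer.

Step 20
Reactants: 24 the E-vinylstannane; 33 the bromodienamide
Product: 34 (R,E)-N-[(1S,5R,6R)-5-[(1E,3E,5E)-7-[(2-hydroxy-5-oxocyclopent-1-en-1-yl)amino]-7-oxohepta-1,3,5-trien-1-yl]-2-oxo-5-(triethylsilyloxy)-7-oxabicyclo[4.1.0]hept-3-en-3-yl]-4-methyloct-2-enamide
Conditions: Pd2(dba)3, AsPh3, DMF/THF, rt, dark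
Reagents that add atoms: none
Why: Stille coupling: zerovalent palladium inserts into the C3'–Br bond, the vinylstannane transmetalates (AsPh3 speeds this for a hindered stannane) and reductive elimination forms C2'–C3' with retention of all alkene geometries under neutral conditions.

Step 21
Reactants: 34 the TES ether of the target
Product: 35 target, (R,E)-N-[(1S,5R,6R)-5-hydroxy-5-[(1E,3E,5E)-7-[(2-hydroxy-5-oxocyclopent-1-en-1-yl)amino]-7-oxohepta-1,3,5-trien-1-yl]-2-oxo-7-oxabicyclo[4.1.0]hept-3-en-3-yl]-4-methyloct-2-enamide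
Conditions: HF·pyridine, pyridine, THF, 0 °C
Reagents that add atoms: none
Why: Fluoride-driven cleavage of the tertiary Si–O bond under pyridine buffering, which should neither open the oxirane nor ionise the tertiary allylic alcohol.

**Compound list**
1 | (S)-4-(tert-butyldimethylsilyloxy)cyclopent-2-en-1-one | O=C1C=C[C@@H](O[Si](C)(C)C(C)(C)C)C1 | starting material
2 | (trimethylsilyl)acetylene | C#C[Si](C)(C)C | starting material
3 | lithium (trimethylsilyl)acetylide | [Li+].[C-]#C[Si](C)(C)C | intermediate
4 | dichlorocerium (trimethylsilyl)acetylide | C[Si](C)(C)C#C[Ce](Cl)Cl | intermediate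
5 | (1R,4S)-4-(tert-butyldimethylsilyloxy)-1-[(trimethylsilyl)ethynyl]cyclopent-2-en-1-ol | O[C@@]1(C#C[Si](C)(C)C)C=C[C@@H](O[Si](C)(C)C(C)(C)C)C1 | intermediate
6 | (1R,4S)-1-[(trimethylsilyl)ethynyl]cyclopent-2-ene-1,4-diol | O[C@@]1(C#C[Si](C)(C)C)C=C[C@@H](O)C1 | intermediate
7 | (R)-4-hydroxy-4-[(trimethylsilyl)ethynyl]cyclopent-2-en-1-one | O[C@@]1(C#C[Si](C)(C)C)C=CC(=O)C1 | intermediate
8 | (R)-4-(triethylsilyloxy)-4-[(trimethylsilyl)ethynyl]cyclopent-2-en-1-one | CC[Si](CC)(CC)O[C@@]1(C#C[Si](C)(C)C)C=CC(=O)C1 | intermediate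
9 | (1S,4S,5R)-4-(triethylsilyloxy)-4-[(trimethylsilyl)ethynyl]-6-oxabicyclo[3.1.0]hexan-2-one | O=C1C[C@](O[Si](CC)(CC)CC)(C#C[Si](C)(C)C)[C@@H]2O[C@@H]21 | intermediate
10 | bromoform | BrC(Br)Br | starting material
11 | trimethylsilyl enol ether of 9 (C1=C3 enol ether, other centres as in 9) | C[Si](C)(C)OC1=C[C@](O[Si](CC)(CC)CC)(C#C[Si](C)(C)C)[C@@H]2O[C@@H]21 | intermediate
12 | gem-dibromocyclopropane adduct of 11 (CBr2 bridging C1 and C3, drawn anti to OTES) | C[Si](C)(C)O[C@@]12C(Br)(Br)[C@@H]1[C@](O[Si](CC)(CC)CC)(C#C[Si](C)(C)C)[C@@H]3O[C@@H]32 | intermediate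
13 | (1S,5S,6R)-3-bromo-5-(triethylsilyloxy)-5-[(trimethylsilyl)ethynyl]-7-oxabicyclo[4.1.0]hept-3-en-2-one | BrC1=C[C@](O[Si](CC)(CC)CC)(C#C[Si](C)(C)C)[C@@H]2O[C@@H]2C1=O | intermediate
14 | (R)-4-benzyl-2-oxazolidinone | O=C1N[C@H](Cc2ccccc2)CO1 | starting material
15 | hexanoyl chloride | CCCCCC(Cl)=O | starting material
16 | (R)-4-benzyl-3-hexanoyloxazolidin-2-one | CCCCCC(=O)N1[C@H](Cc2ccccc2)COC1=O | intermediate
17 | sodium Z-enolate of 16 | CCCC/C=C(\[O-])N1[C@H](Cc2ccccc2)COC1=O.[Na+] | intermediate
18 | (R)-4-benzyl-3-[(R)-2-methylhexanoyl]oxazolidin-2-one | CCCC[C@@H](C)C(=O)N1[C@H](Cc2ccccc2)COC1=O | intermediate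
19 | (R)-2-methylhexan-1-ol | CCCC[C@@H](C)CO | intermediate
20 | (R)-2-methylhexanal | CCCC[C@@H](C)C=O | intermediate
21 | (R,E)-4-methyloct-2-enamide | CCCC[C@@H](C)/C=C/C(N)=O | intermediate
22 | (R,E)-4-methyl-N-[(1S,5S,6R)-2-oxo-5-(triethylsilyloxy)-5-[(trimethylsilyl)ethynyl]-7-oxabicyclo[4.1.0]hept-3-en-3-yl]oct-2-enamide | CCCC[C@@H](C)/C=C/C(=O)NC1=C[C@](O[Si](CC)(CC)CC)(C#C[Si](C)(C)C)[C@@H]2O[C@@H]2C1=O | intermediate
23 | (R,E)-N-[(1S,5S,6R)-5-ethynyl-2-oxo-5-(triethylsilyloxy)-7-oxabicyclo[4.1.0]hept-3-en-3-yl]-4-methyloct-2-enamide | CCCC[C@@H](C)/C=C/C(=O)NC1=C[C@](O[Si](CC)(CC)CC)(C#C)[C@@H]2O[C@@H]2C1=O | intermediate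
24 | (R,E)-4-methyl-N-[(1S,5S,6R)-2-oxo-5-[(E)-2-(tributylstannyl)ethenyl]-5-(triethylsilyloxy)-7-oxabicyclo[4.1.0]hept-3-en-3-yl]oct-2-enamide | CCCC[C@@H](C)/C=C/C(=O)NC1=C[C@](O[Si](CC)(CC)CC)(/C=C/[Sn](CCCC)(CCCC)CCCC)[C@@H]2O[C@@H]2C1=O | intermediate
25 | pyridine–sulfur trioxide complex | [O-]S(=O)(=O)[n+]1ccccc1 | starting material
26 | glutaconaldehyde potassium salt | [K+].[O-]/C=C/C=C/C=O | intermediate
27 | (2E,4E)-5-bromopenta-2,4-dienal | Br/C=C/C=C/C=O | intermediate
28 | (2E,4E)-5-bromopenta-2,4-dienoic acid | Br/C=C/C=C/C(O)=O | intermediate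
29 | cyclopentane-1,3-dione | O=C1CCC(=O)C1 | starting material
30 | 2-nitrocyclopentane-1,3-dione (enol form) | O=C1CCC(O)=C1[N+](=O)[O-] | intermediate
31 | 2-amino-3-hydroxycyclopent-2-en-1-one hydrochloride | NC1=C(O)CCC1=O.Cl | intermediate
32 | (2E,4E)-5-bromopenta-2,4-dienoyl chloride | Br/C=C/C=C/C(Cl)=O | intermediate
33 | (2E,4E)-5-bromo-N-(2-hydroxy-5-oxocyclopent-1-en-1-yl)penta-2,4-dienamide | Br/C=C/C=C/C(=O)NC1=C(O)CCC1=O | intermediate
34 | TES ether of the target | CCCC[C@@H](C)/C=C/C(=O)NC1=C[C@](O[Si](CC)(CC)CC)(/C=C/C=C/C=C/C(=O)NC2=C(O)CCC2=O)[C@@H]2O[C@@H]2C1=O | intermediate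
35 | target CNP0259807.5 | CCCC[C@@H](C)/C=C/C(=O)NC1=C[C@](O)(/C=C/C=C/C=C/C(=O)NC2=C(O)CCC2=O)[C@@H]2O[C@@H]2C1=O | target

**Step count and risks**
Total: 21 steps. Longest linear sequence: 11 steps (steps 1–6, 11–13, 20, 21 from compound 1).

Step 6 (key step). What may go wrong: expulsion of the C4 silyloxy group or oxirane opening if silylation of the enolate lags, carbene addition to the alkyne, attack of tert-butoxide on the bromo enone, or incomplete opening of the cyclopropane. Fallback, setting out from 9 and returning at 22: the enol ether 11 is made as before but isolated, then cyclopropanated with the zinc methylene carbenoid (Et2Zn, CH2I2; Simmons–Smith) to the siloxycyclopropane F1. FeCl3 in DMF cleaves the C1–C3 bond oxidatively (Ito–Saegusa ring enlargement) to the ring-expanded 3-chloro ketone F2, which NaOAc in MeOH dehydrochlorinates to the halogen-free epoxy enone F3. α-Iodination with I2/pyridine (addition–elimination through the pyridinium enolate) gives the 2-iodo enone F4, which replaces 13 in the CuI amidation with 21 and delivers 22.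

Step 11. What may go wrong: stalled insertion of copper into the hindered C2–Br bond, base-induced opening of the oxirane at 60 °C, or loss of the C-silyl group followed by copper acetylide side reactions. Fallback, setting out from 13 and returning at 22: 13 is coupled with benzophenone imine (Pd2(dba)3, Xantphos, Cs2CO3, toluene; Buchwald–Hartwig amination of a vinyl bromide) to the N-diphenylmethylene enamine F5. Transimination with NH2OH·HCl/NaOAc in MeOH frees the primary 2-amino enone F6. Separately, aldehyde 20 is homologated with the dianion of diethylphosphonoacetic acid (Horner–Wadsworth–Emmons) to (R,E)-4-methyloct-2-enoic acid F7, which 1-chloro-N,N,2-trimethylpropenylamine converts into (R,E)-4-methyloct-2-enoyl chloride F8. Acylation of F6 with F8 (pyridine, CH2Cl2, 0 °C) gives 22.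

Step 20. What may go wrong: protodestannylation of the vinylstannane by the acidic enol of 33, slow transmetalation at the neopentyl-type stannane, or isomerisation and decay of the polyene. Fallback, setting out from 24 and returning at 34: 24 is coupled under the same Stille conditions with the neutral bromodienal 27 to the trienal F9. Pinnick oxidation gives the trienoic acid F10, pivaloyl chloride/Et3N its pivalic mixed anhydride F11, and aminolysis with 31 gives 34.

**Further compounds**
F1 | step 6 | methylene cyclopropane adduct of 11 (1-trimethylsilyloxy, CH2 bridging C1 and C3) | C[Si](C)(C)O[C@@]12C[C@@H]1[C@](O[Si](CC)(CC)CC)(C#C[Si](C)(C)C)[C@@H]3O[C@@H]32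
F2 | step 6 | 4-chloro-5-(triethylsilyloxy)-5-[(trimethylsilyl)ethynyl]-7-oxabicyclo[4.1.0]heptan-2-one (chlorine-bearing carbon unassigned, other centres as in 9) | O=C1CC(Cl)[C@](O[Si](CC)(CC)CC)(C#C[Si](C)(C)C)[C@@H]2O[C@@H]21
F3 | step 6 | 5-(triethylsilyloxy)-5-[(trimethylsilyl)ethynyl]-7-oxabicyclo[4.1.0]hept-3-en-2-one (bromine-free analogue of 13) | O=C1C=C[C@](O[Si](CC)(CC)CC)(C#C[Si](C)(C)C)[C@@H]2O[C@@H]21
F4 | step 6 | 3-iodo analogue of 13 | IC1=C[C@](O[Si](CC)(CC)CC)(C#C[Si](C)(C)C)[C@@H]2O[C@@H]2C1=O
F5 | step 11 | 3-(diphenylmethyleneamino) analogue of 13 | C(=NC1=C[C@](O[Si](CC)(CC)CC)(C#C[Si](C)(C)C)[C@@H]2O[C@@H]2C1=O)(c1ccccc1)c1ccccc1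
F6 | step 11 | 3-amino analogue of 13 | NC1=C[C@](O[Si](CC)(CC)CC)(C#C[Si](C)(C)C)[C@@H]2O[C@@H]2C1=O
F7 | step 11 | (R,E)-4-methyloct-2-enoic acid | CCCC[C@@H](C)/C=C/C(O)=O
F8 | step 11 | (R,E)-4-methyloct-2-enoyl chloride | CCCC[C@@H](C)/C=C/C(Cl)=O
F9 | step 20 | trienal from 24 and 27 | CCCC[C@@H](C)/C=C/C(=O)NC1=C[C@](O[Si](CC)(CC)CC)(/C=C/C=C/C=C/C=O)[C@@H]2O[C@@H]2C1=O
F10 | step 20 | corresponding (2E,4E,6E)-trienoic acid | CCCC[C@@H](C)/C=C/C(=O)NC1=C[C@](O[Si](CC)(CC)CC)(/C=C/C=C/C=C/C(O)=O)[C@@H]2O[C@@H]2C1=O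
F11 | step 20 | pivalic mixed anhydride of F10 | CCCC[C@@H](C)/C=C/C(=O)NC1=C[C@](O[Si](CC)(CC)CC)(/C=C/C=C/C=C/C(=O)OC(=O)C(C)(C)C)[C@@H]2O[C@@H]2C1=O
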